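**Retrosynthetic overview**
1. Ester C–O bond: the target comes from henicosanoic acid and 2-phenylethanol (DCC/DMAP esterification, last step).
2. C1 oxidation level: the acid comes from henicosan-1-ol, which comes from henicos-1-ene by anti-Markovnikov hydroboration–oxidation.
3. C4–O removal: henicos-1-ene comes from henicos-1-en-4-ol by xanthate formation and radical deoxygenation.
4. Key C3–C4 bond: henicos-1-en-4-ol comes from octadecanal (made from octadecan-1-ol) and allylmagnesium bromide, a C18 + C3 carbonyl allylation.
5. No ring is formed; the benzene ring is bought with 2-phenylethanol.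

Assumption: the target has no stereocentre, so no enantiocontrol is needed; the carbinol centre made in step 2 is racemic and is erased in step 4.

**Route**

Step 1
Reactants: 1 octadecan-1-ol
Product: 2 octadecanal
Conditions: TEMPO (10 mol%), PhI(OAc)2 (1.1 equiv), CH2Cl2, rt
Reagents that add atoms: none
Why: TEMPO/oxoammonium-catalysed alcohol oxidation with PhI(OAc)2 as terminal oxidant stops at the aldehyde in anhydrous CH2Cl2 because no hydrate can form; the aldehyde is used at once.

Step 2
Reactants: 2 octadecanal; 3 allylmagnesium bromide
Product: 5 henicos-1-en-4-ol (racemic), via bromomagnesium henicos-1-en-4-olate 4 (not isolated)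
Conditions: 3 (1.3 equiv, 1.0 M in Et2O), THF, 0 °C → rt; then sat. aq. NH4Cl
Reagents that add atoms: none
Why: Carbonyl allylation (allyl Grignard addition through a cyclic six-membered transition state) is fast enough to outrun enolisation and joins the C18 and C3 fragments; the new C4 carbinol centre is formed racemic on purpose because it is deleted in step 4.

Step 3
Reactants: 5 henicos-1-en-4-ol (racemic)
Product: 8 O-(henicos-1-en-4-yl) S-methyl carbonodithioate (racemic), via sodium henicos-1-en-4-olate 6 (not isolated), via sodium O-(henicos-1-en-4-yl) carbonodithioate 7 (not isolated)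
Conditions: NaH (1.5 equiv), THF, 0 °C → rt; CS2 (3 equiv), rt; MeI (3 equiv), rt
Reagents that add atoms: carbon disulfide, S=C=S; iodomethane, CI
Why: Xanthate formation (first half of a Barton–McCombie deoxygenation): the alkoxide adds to CS2 and the soft xanthate sulfur is S-methylated, and the isolated terminal alkene is inert to all three reagents.

Step 4
Reactants: 8 O-(henicos-1-en-4-yl) S-methyl carbonodithioate (racemic)
Product: 9 henicos-1-ene
Conditions: Bu3SnH (1.5 equiv), AIBN (0.2 equiv), toluene, 110 °C; aq. KF work-up
Reagents that add atoms: none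
Why: Barton–McCombie radical deoxygenation: the stannyl radical adds to C=S, the secondary C4 radical fragments off and abstracts H from Bu3SnH, and its closure to a cyclopropylcarbinyl radical is reversible and disfavoured, so the terminal alkene survives and the only stereocentre is removed.

Step 5
Reactants: 9 henicos-1-ene
Product: 11 henicosan-1-ol, via 9-henicosyl-9-BBN 10 (not isolated)
Conditions: 9-BBN (1.3 equiv, 0.5 M in THF), 0 °C → rt; then 3 M NaOH, 30% H2O2, 0 → 50 °C
Reagents that add atoms: hydrogen peroxide, OO
Why: Brown hydroboration–oxidation with the bulky 9-BBN places boron at the terminal carbon with >99:1 selectivity, and alkaline peroxide replaces B by OH with retention.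

Step 6
Reactants: 11 henicosan-1-ol
Product: 13 henicosanoic acid, via henicosanal 12 (not isolated)
Conditions: Jones reagent (CrO3, H2SO4, H2O), acetone/CH2Cl2, 0 °C → rt; iPrOH quench
Reagents that add atoms: water, O
Why: Jones oxidation takes the primary alcohol to the aldehyde, whose hydrate is oxidised further to the acid, and the saturated chain has nothing else that can be oxidised.

Step 7
Reactants: 13 henicosanoic acid; 14 2-phenylethanol
Product: 16 2-phenylethyl henicosanoate, via O-henicosanoyl-N,N'-dicyclohexylisourea 15 (not isolated)
Conditions: DCC (1.2 equiv), DMAP (0.1 equiv), 14 (1.2 equiv), CH2Cl2, 0 °C → rt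
Reagents that add atoms: none
Why: Steglich esterification: DCC activates the acid as the O-acylisourea, DMAP relays the acyl group to the unhindered primary alcohol, and the insoluble urea is filtered off from the non-polar ester.

**Compound list**
1 | octadecan-1-ol (stearyl alcohol) | CCCCCCCCCCCCCCCCCCO | starting material
2 | octadecanal | CCCCCCCCCCCCCCCCCC=O | intermediate
3 | allylmagnesium bromide (prop-2-en-1-ylmagnesium bromide) | C=CC[Mg]Br | starting material
4 | bromomagnesium henicos-1-en-4-olate (racemic) | CCCCCCCCCCCCCCCCCC(CC=C)O[Mg]Br | intermediate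
5 | henicos-1-en-4-ol (racemic) | CCCCCCCCCCCCCCCCCC(O)CC=C | intermediate
6 | sodium henicos-1-en-4-olate (racemic) | CCCCCCCCCCCCCCCCCC([O-])CC=C.[Na+] | intermediate
7 | sodium O-(henicos-1-en-4-yl) carbonodithioate (racemic xanthate salt) | CCCCCCCCCCCCCCCCCC(CC=C)OC(=S)[S-].[Na+] | intermediate
8 | O-(henicos-1-en-4-yl) S-methyl carbonodithioate (racemic xanthate) | CCCCCCCCCCCCCCCCCC(CC=C)OC(=S)SC | intermediate
9 | henicos-1-ene | CCCCCCCCCCCCCCCCCCCC=C | intermediate
10 | 9-henicosyl-9-BBN (9-henicosyl-9-borabicyclo[3.3.1]nonane) | CCCCCCCCCCCCCCCCCCCCCB1C2CCCC1CCC2 | intermediate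
11 | henicosan-1-ol | CCCCCCCCCCCCCCCCCCCCCO | intermediate
12 | henicosanal | CCCCCCCCCCCCCCCCCCCCC=O | intermediate
13 | henicosanoic acid (heneicosanoic acid) | CCCCCCCCCCCCCCCCCCCCC(=O)O | intermediate
14 | 2-phenylethanol | OCCc1ccccc1 | starting material
15 | O-henicosanoyl-N,N'-dicyclohexylisourea | CCCCCCCCCCCCCCCCCCCCC(=O)OC(=NC1CCCCC1)NC1CCCCC1 | intermediate
16 | 2-phenylethyl henicosanoate (phenylethyl n-heneicosanoate, achiral) | CCCCCCCCCCCCCCCCCCCCC(=O)OCCc1ccccc1 | target

**Totals**
Total step count: 7. Longest linear sequence: 7 steps (1 → 2 → 5 → 8 → 9 → 11 → 13 → 16).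

**Three steps most likely to fail, with fallbacks**

Step 4 (radical deoxygenation). The chain can stall, and tin residues are hard to separate from a pure hydrocarbon. The fallback sets out from alcohol 5 (so it also bypasses step 3) and comes back at 9, replacing the radical method by an ionic one. Alcohol 5 is treated with TsCl, pyridine and catalytic DMAP in CH2Cl2 at 0 °C → rt to give henicos-1-en-4-yl 4-methylbenzenesulfonate F1 (racemic). F1 is then reduced by SN2 hydride displacement with LiEt3BH (2.5 equiv) in THF at 0 °C → rt to give henicos-1-ene 9.

Step 6 (Jones oxidation). The waxy alcohol dissolves poorly, and the hemiacetal of 12 with unreacted 11 can be oxidised to a wax-ester by-product. The fallback sets out from 11 and comes back at the target 16, avoiding chromium and the free acid. Alcohol 11 is oxidised with TEMPO/PhI(OAc)2 in CH2Cl2 only as far as henicosanal 12, which is isolated this time. Aldehyde 12 is converted with I2/KOH in MeOH–THF at 0 °C (oxidation of the methyl hemiacetal) into methyl henicosanoate F2. F2 is transesterified with 2-phenylethanol 14 (3 equiv) and catalytic Ti(OiPr)4 in refluxing toluene, with methanol distilled off, to give 16.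

Step 7 (carbodiimide coupling). The acid is sparingly soluble in cold CH2Cl2, so slow acyl transfer can let 15 rearrange to the N-acylurea, and traces of urea are hard to remove from a waxy ester. The fallback sets out from 13 and comes back at 16 by acyl chloride chemistry. Acid 13 is treated with oxalyl chloride (1.5 equiv) and catalytic DMF in CH2Cl2 at rt to give henicosanoyl chloride F3. After evaporation, F3 is acylated onto 2-phenylethanol 14 with pyridine in CH2Cl2 at 0 °C → rt to give 16.

**Further compounds**
F1 | step 4 | henicos-1-en-4-yl 4-methylbenzenesulfonate (racemic) | CCCCCCCCCCCCCCCCCC(CC=C)OS(=O)(=O)c1ccc(C)cc1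
F2 | step 6 | methyl henicosanoate | CCCCCCCCCCCCCCCCCCCCC(=O)OC
F3 | step 7 | henicosanoyl chloride | CCCCCCCCCCCCCCCCCCCCC(=O)Cl
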